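Readings and results are calculated with constants of no real substance, and the scatter is random.

At early times the cedar run shows the pace: 8.3% target at 10.0 s and 44.4% at 50.0 s, both before its second portion. Counting one partner per starting material, the later point reads k = 0.420 L mol⁻¹ s⁻¹. Call the reciprocal of k·c(starting material) the partner life, the time in which partner falls by a factor e at that c(starting material). At the charged 0.050 M it is 0.793 min.

in all of them: starting material 0.050 M

| run | partner | remark | time |
|---|---|---|---|
| cedar | 0.083 M (in portions, 2) | run made earlier; portions every 2.0 min |  |
| gamma | 0.0550 M | everything together at the start | 4.0 min |
| alpha | 0.0550 M (in portions, 2) | the portions of partner follow each other after 2.0 min, the first at the start | 4.0 min |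

cedar run (percent of the starting material charged)

| time / s | target / % |
|---|---|
| 10.0 | 8.3 |
| 20.0 | 22.1 |
| 30.0 | 33.7 |
| 50.0 | 44.4 |

(readings scatter by 1 percentage point)

- what was read earlier has a scatter of 1 percentage point, one standard deviation

- the flask that ends with the higher amount of target, in percent of the starting material charged, or "neither" when 2 percentage points or less lies between them (gamma / alpha / neither)
- final target, as a percentage of the starting material charged, in gamma
- final target, as a percentage of the starting material charged, in alpha

Gamma and alpha look nearly the same, with equal charges and equal time. In gamma, 4.0 min is 5.04 partner lives, so the time is longer than the life. Alpha's second portion meets less starting material than the charge, so the answer goes round once more: if the first portion reacts one to one, 0.02250 M of starting material stands, which gives a life of 1.76 min. The interval of 2.0 min is then 1.14 lives. The c(starting material) of gamma falls too, but even at that longer life gamma's 4.0 min is 2.27 lives, more than alpha's second portion has, so my own reckoning puts gamma ahead.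

The forecast also says gamma, with 89% (82% to 93%) in gamma and 82% (75% to 87%) in alpha: “Dosing simply loses concentration time”.

The flasks give 71.1% in gamma and 62.1% in alpha.

    starting material + partner → intermediate (k = 0.703 L mol⁻¹ s⁻¹)
    starting material → side product (k = 0.00302 s⁻¹)
    intermediate → target (k = 0.107 s⁻¹)
    partner → decomposed reagent (k = 0.00864 s⁻¹)

At 4.00 min, gamma holds 1.51% of its partner, and beside the target stand 18.2% side product and 0.0186 M decomposed reagent. The neighbour of gamma charged with 0.022 M of partner has partner as limiting reagent at 0.440 equiv. Its second-round life is 1.42 min, so 4.0 min reckons 5.98% of partner left. That flask holds 0.19% of its partner, 31% of its starting material and 33.0% target.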